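**What stays put.** In the earlier closed flasks the product in mM reads close together at one early time: at 8.00 min beta holds 11.9 mM, epsilon 11.1 mM and delta 11.7 mM, though the charges run from 24 mM to 54 mM. So we reckon c(product) in mM, not in percent.

common to all: free catalyst 36 µM; impurity 9.7 µM; added ligand 29 µM

| run | substrate | reagent | remark | time |
|---|---|---|---|---|
| beta | 36 mM | 144 mM | run made earlier |  |
| epsilon | 24 mM | 144 mM | run made earlier |  |
| delta | 54 mM | 144 mM | run made earlier |  |
| midnight | 36 mM | 144 mM | one stirred flow tank at steady state, fed with the mixture as stated, mean residence time 40 min |  |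
| noon | 36 mM (fed, over 32.0 min) | 144 mM | all but substrate at the start; substrate goes in evenly over 32.0 min, the run ends at 40 min | 40 min |
| summer | 36 mM | 144 mM (fed, over 32.0 min) | all but reagent at the start; reagent goes in evenly over 32.0 min, the run ends at 40 min | 40 min |
| autumn | 36 mM | 144 mM | a closed flask charged with all of it at once and left for 40 min | 40 min |

| beta: time / min | beta: product / % | epsilon: time / min | epsilon: product / % | delta: time / min | delta: product / % |
|---|---|---|---|---|---|
| 2.00 | 13.0 | 3.00 | 25.8 | 2.50 | 11.9 |
| 3.00 | 18.6 | 5.00 | 33.7 | 8.00 | 21.6 |
| 5.00 | 25.9 | 8.00 | 46.1 | 15.0 | 32.4 |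
| 8.00 | 33.0 | 15.0 | 64.1 | 20.0 | 32.2 |
| 15.0 | 44.7 | 25.0 | 77.9 | 30.0 | 40.1 |
| 25.0 | 58.2 | 40.0 | 89.5 | 40.0 | 45.9 |

(standard deviation of a reading: 1 percentage point)

- the stated concentrations are those of everything mixed, before any reaction; amounts are the same in each set-up
- the feed brings no volume worth counting
- the earlier runs were made in a closed, stirred flask

- the set-up with the highest amount of product at the outlet or at the end, in percent of the substrate put in ("none" if the first two lie within 2 percentage points) (midnight / noon / summer / autumn / none)
- amount of product at the outlet or at the end, in percent of the substrate put in, midnight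
- amount of product at the outlet or at the end, in percent of the substrate put in, noon
- amount of product at the outlet or at the end, in percent of the substrate put in, summer
- amount of product at the outlet or at the end, in percent of the substrate put in, autumn

**Main step.** Suppose the catalytic round kept its opening speed. Beta reaches 4.68 mM at 2.00 min, a rate of 2.34 mM min⁻¹, which over 40 min would make 93.6 mM, more than the 36 mM charged.

**Adding impurity.** If impurity takes catalyst one for one, 26.9 % of the catalyst goes, and the same reckoning gives 68.4 mM, still more than the charge.

**The rest.** The readings slow further than that: beta makes 0.486 mM min⁻¹ between 15.0 min and 25.0 min, less than the opening rate cut by the impurity's share, 1.71 mM min⁻¹. Delta reads 24.8 mM at 40.0 min, with 29.2 mM of substrate still there. We call this reading the product budget: the mM made by that time in a closed flask with these charges of reagent, free catalyst, impurity and added ligand, read while substrate remains. It carries the scatter of 1 percentage point on the percent reading. Autumn's charge of 36 mM is above it, so our own estimate for autumn is 68.9 %.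

**The forecast.** It names autumn as best, with 48 % for midnight, 58 % for noon, 63 % for summer and 71 % for autumn, above our autumn figure, and it reads the slowing as “strong product inhibition”.

**The result.** Best is noon at 74.3 %, above midnight at 66.7 %, autumn at 68.3 % and summer at 16.3 %, which the forecast had at 63 %. At 40.0 min spent catalyst B, an off-cycle form, holds 68.6 % of the catalyst charged in summer and 47.9 % in noon. Held against the closed-flask budget of 24.8 mM, noon made 26.7 mM and summer 5.87 mM.

    reagent + free catalyst ⇌ catalyst intermediate A (K = 2.90 L mol⁻¹, k = 3400 L mol⁻¹ s⁻¹)
    catalyst intermediate A → catalyst intermediate B (k = 14.0 s⁻¹)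
    substrate + catalyst intermediate B → catalyst intermediate C (k = 130 L mol⁻¹ s⁻¹)
    catalyst intermediate C ⇌ free catalyst + product (K = 0.0670 M, k = 490 s⁻¹)
    free catalyst + impurity → spent catalyst A (k = 34000 L mol⁻¹ s⁻¹)
    free catalyst + added ligand ⇌ idle complex (K = 20000 L mol⁻¹, k = 82.0 L mol⁻¹ s⁻¹)
    2 free catalyst → spent catalyst B (k = 740 L mol⁻¹ s⁻¹)

**Second flask.** For the noon recipe with 90 mM of substrate, the closed-flask budget, taken as an estimate for this dosed flask, gives 27.6 %; the computed flask gives 32.5 %.

The data are calculated for an exercise, and the scatter is random.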